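**Retrosynthetic overview**
- The 1,2-dioxane is formed last: silane reduction of a C11 peroxyketal acetate, which comes from H2O2 opening of a (7S,8S)-epoxy enone followed by transannular peroxy-hemiketalisation.
- The epoxide comes from Shi epoxidation of a macrocyclic trienone lactone in which C7=C8 is the only electron-rich alkene.
- The 14-membered carbocycle and the trans α-methylene-γ-lactone come from one chiral-phosphoric-acid-catalysed macrocyclising allylboration–lactonisation (C1–C2 bond; sets C1 and C2).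
- The seco precursor comes from Nozaki–Hiyama–Kishi coupling (C11–C12) of a farnesol-derived C2–C11 aldehyde with a (Z)-vinyl iodide/allylboronate built from but-2-yn-1-ol, methyl propiolate and ICH2Bpin.
- Ring order: 14-membered carbocycle, then γ-lactone (same step), then epoxide, then 1,2-dioxane.

**Numbering and reading of the target (assumption):** cembrane numbering is used: C1 (ring CH carrying C15), C2 (lactone CH–O), C3=C4(Me), C7, C8(Me), C11, C12(Me)=C13, C14, C15(=C17H2)–C16(=O)–O–C2. In this numbering the SMILES reads 1S,2R,3E,7S,8R,11S,12Z, with a trans-fused lactone and with C7 and C12 cis on the dioxane.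

**Abbreviations:** Bpin = 4,4,5,5-tetramethyl-1,3,2-dioxaborolan-2-yl; (S)-TRIP = (S)-3,3'-bis(2,4,6-triisopropylphenyl)-1,1'-binaphthyl-2,2'-diyl hydrogen phosphate; ent-Shi ketone = 1,2:4,5-di-O-isopropylidene-β-L-erythro-2,3-hexodiulo-2,6-pyranose; TEMPO = 2,2,6,6-tetramethylpiperidin-1-oxyl.

## Route

Step 1
Reactants: 1 (2E,6E)-farnesol
Product: 2 (2E,6E)-10-bromo-3,7,11-trimethyldodeca-2,6-diene-1,11-diol (racemic)
Conditions: NBS, THF/H2O, 0 °C
Reagents that add atoms: N-bromosuccinimide O=C1CCC(=O)N1Br; water O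
Why: Bromohydrin formation (van Tamelen conditions) is selective for the terminal, most exposed trisubstituted alkene in aqueous THF; the new stereocentre is racemic and is excised in step 3.

Step 2
Reactants: 2 (2E,6E)-10-bromo-3,7,11-trimethyldodeca-2,6-diene-1,11-diol
Product: 3 (2E,6E)-10,11-epoxy-3,7,11-trimethyldodeca-2,6-dien-1-ol (racemic)
Conditions: K2CO3, MeOH, rt
Reagents that add atoms: none
Why: Intramolecular Williamson etherification of the bromohydrin closes the epoxide.

Step 3
Reactants: 3 (2E,6E)-10,11-epoxy-3,7,11-trimethyldodeca-2,6-dien-1-ol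
Product: 4 (4E,8E)-10-hydroxy-4,8-dimethyldeca-4,8-dienal
Conditions: H5IO6, THF/Et2O, 0 °C
Reagents that add atoms: none
Why: Periodic acid hydrolyses the epoxide and cleaves the glycol (Malaprade cleavage), removing the racemic carbon as acetone and leaving the achiral C2–C11 aldehyde.

Step 4
Reactants: 5 but-2-yn-1-ol
Product: 6 (Z)-3-iodobut-2-en-1-ol
Conditions: NaAlH2(OCH2CH2OMe)2, THF, 0 °C to rt; then I2, −78 to 0 °C
Reagents that add atoms: iodine II
Why: Hydroxyl-directed trans-hydroalumination puts aluminium on C3 anti to the new C2–H, and iodinolysis with retention gives the Z-vinyl iodide that becomes the 12Z alkene.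

Step 5
Reactants: 6 (Z)-3-iodobut-2-en-1-ol
Product: 7 (Z)-1-bromo-3-iodobut-2-ene
Conditions: CBr4, PPh3, CH2Cl2, 0 °C
Reagents that add atoms: carbon tetrabromide BrC(Br)(Br)Br
Why: Appel bromination of the primary allylic alcohol proceeds without touching the vinyl iodide or the alkene geometry.

Step 6
Reactants: 7 (Z)-1-bromo-3-iodobut-2-ene; 8 methyl propiolate
Product: 9 methyl (Z)-6-iodohept-5-en-2-ynoate
Conditions: CuI (10 mol %), K2CO3, Bu4NI (10 mol %), DMF, rt
Reagents that add atoms: none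
Why: Copper acetylide allylation (SN2 coupling of the terminal alkyne with the allylic bromide) forms C14–C1; the vinyl iodide is inert at room temperature.

Step 7
Reactants: 9 methyl (Z)-6-iodohept-5-en-2-ynoate; 10 2-(iodomethyl)-4,4,5,5-tetramethyl-1,3,2-dioxaborolane
Product: 12 methyl (2Z,5Z)-6-iodo-2-[(4,4,5,5-tetramethyl-1,3,2-dioxaborolan-2-yl)methyl]hepta-2,5-dienoate, via aluminium allenolate 11 (not isolated)
Conditions: iBu2AlH, HMPA, THF, 0 °C; then 10, 0 °C to rt
Reagents that add atoms: none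
Why: Conjugate hydroalumination of the ynoate gives allenolate 11, which is alkylated at C2 by ICH2Bpin (boron ate complex, 1,2-shift) on the side of the C3–H, so CH2Bpin ends trans to the C4 chain (2Z), the geometry needed for an anti allylboration.

Step 8
Reactants: 4 (4E,8E)-10-hydroxy-4,8-dimethyldeca-4,8-dienal; 12 methyl (2Z,5Z)-6-iodo-2-[(4,4,5,5-tetramethyl-1,3,2-dioxaborolan-2-yl)methyl]hepta-2,5-dienoate
Product: 13 methyl (2Z,5Z,10E,14E)-7,16-dihydroxy-6,10,14-trimethyl-2-[(4,4,5,5-tetramethyl-1,3,2-dioxaborolan-2-yl)methyl]hexadeca-2,5,10,14-tetraenoate (racemic carbinol)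
Conditions: CrCl2 (6 equiv), NiCl2 (2 mol %), DMSO, rt
Reagents that add atoms: none
Why: Nozaki–Hiyama–Kishi coupling adds the alkenylchromium to the aliphatic aldehyde with retention of the Z geometry and tolerates the ester, the free hydroxyl and the ester-deactivated allylboronate; the uncontrolled C11 carbinol is oxidised to the ketone in step 11.

Step 9
Reactants: 13 methyl (2Z,5Z,10E,14E)-7,16-dihydroxy-6,10,14-trimethyl-2-[(4,4,5,5-tetramethyl-1,3,2-dioxaborolan-2-yl)methyl]hexadeca-2,5,10,14-tetraenoate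
Product: 14 methyl (2Z,5Z,10E,14E)-7-hydroxy-6,10,14-trimethyl-16-oxo-2-[(4,4,5,5-tetramethyl-1,3,2-dioxaborolan-2-yl)methyl]hexadeca-2,5,10,14-tetraenoate (racemic carbinol)
Conditions: TEMPO (10 mol %), PhI(OAc)2 (1.1 equiv), CH2Cl2, rt
Reagents that add atoms: none
Why: Oxoammonium (TEMPO) oxidation is selective for the primary allylic alcohol over the hindered secondary one, giving the E-enal without touching the C–B bond.

Step 10
Reactants: 14 methyl (2Z,5Z,10E,14E)-7-hydroxy-6,10,14-trimethyl-16-oxo-2-[(4,4,5,5-tetramethyl-1,3,2-dioxaborolan-2-yl)methyl]hexadeca-2,5,10,14-tetraenoate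
Product: 16 (1S,2R,3E,7E,12Z)-11-hydroxycembra-3,7,12,15(17)-tetraen-16,2-olide (both C11 epimers), via macrocyclic pinacol borate 15 (not isolated)
Conditions: (S)-TRIP (20 mol %), 4 Å MS, toluene, 40 °C, slow addition of 14 over 24 h (final 5 mM); then p-TsOH·H2O (20 mol %), rt
Reagents that add atoms: none
Why: Proposed new method: a chiral-phosphoric-acid-catalysed macrocyclising allylboration–lactonisation, in which the acid hydrogen-bonds to a boronate oxygen (raising the boron Lewis acidity that the ester-deactivated reagent needs) and to the formyl C–H, so the enal and the tethered allylboronate react through one closed chair with C3 and C14 equatorial (anti adduct, hence trans lactone, C1 S) while the (S)-acid is expected to expose the aldehyde Si face (C2 R) by analogy with the known (R)-acid/Re-face sense, and p-TsOH then closes the γ-lactone; the closest known reactions are the chiral-phosphoric-acid-catalysed intermolecular allylboration of aldehydes with allyl- and crotyl-Bpin and the acid-accelerated intermolecular allylboration–lactonisation of 2-alkoxycarbonyl allylboronates, neither shown intramolecularly for a macrocycle or enantioselectively for this reagent class; C11 is kept as the alcohol here so the boronate cannot add to a C11 carbonyl through a five-membered ring, and C1 and C2 are the first stereocentres carried into the target.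

Step 11
Reactants: 16 (1S,2R,3E,7E,12Z)-11-hydroxycembra-3,7,12,15(17)-tetraen-16,2-olide
Product: 17 (1S,2R,3E,7E,12Z)-11-oxocembra-3,7,12,15(17)-tetraen-16,2-olide
Conditions: MnO2 (20 equiv), CH2Cl2, rt
Reagents that add atoms: none
Why: MnO2 allylic oxidation converges both C11 epimers on one Z-enone and makes C12=C13 electron-poor for the next step.

Step 12
Reactants: 17 (1S,2R,3E,7E,12Z)-11-oxocembra-3,7,12,15(17)-tetraen-16,2-olide
Product: 18 (1S,2R,3E,7S,8S,12Z)-7,8-epoxy-11-oxocembra-3,12,15(17)-trien-16,2-olide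
Conditions: ent-Shi ketone (30 mol %), KHSO5 (as 2KHSO5·KHSO4·K2SO4), K2CO3, Bu4NHSO4, MeCN/CH2(OMe)2/aq. Na2B4O7 buffer, 0 °C
Reagents that add atoms: potassium peroxymonosulfate [K+].[O-]S(=O)(=O)OO
Why: Shi epoxidation (chiral dioxirane, spiro transition state) with the L-series ketone gives the (S,S)-epoxide of an E-trisubstituted alkene under catalyst control, and C7=C8 is the only electron-rich alkene (C3=C4 carries the allylic lactone oxygen; C12=C13 and C15=C17 are conjugated to carbonyls).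

Step 13
Reactants: 18 (1S,2R,3E,7S,8S,12Z)-7,8-epoxy-11-oxocembra-3,12,15(17)-trien-16,2-olide
Product: 20 (1S,2R,3E,7S,8R,12Z)-7,11-dihydroxy-8,11-epidioxycembra-3,12,15(17)-trien-16,2-olide (peroxyhemiketal; C11 anomers), via hydroperoxy alcohol 19 (not isolated)
Conditions: H2O2 (anhydrous, in Et2O, 10 equiv), H3PMo12O40 (5 mol %), Et2O, 0 °C to rt
Reagents that add atoms: hydrogen peroxide OO
Why: Acid-catalysed perhydrolysis of the trisubstituted epoxide puts H2O2 on the tertiary C8 with inversion (8S to 8R, C7 untouched), and the hydroperoxide then adds to the C11 ketone to give the six-membered peroxyhemiketal; all remaining alkenes are deactivated toward the peroxo-molybdate.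

Step 14
Reactants: 20 (1S,2R,3E,7S,8R,12Z)-7,11-dihydroxy-8,11-epidioxycembra-3,12,15(17)-trien-16,2-olide
Product: 21 (1S,2R,3E,7S,8R,12Z)-7,11-diacetoxy-8,11-epidioxycembra-3,12,15(17)-trien-16,2-olide
Conditions: Ac2O, pyridine, DMAP (cat.), CH2Cl2, 0 °C
Reagents that add atoms: acetic anhydride CC(=O)OC(C)=O
Why: DMAP-catalysed acylation installs the C7 acetate of the target (so the C7 oxygen can no longer compete for C11) and turns the hemiketal OH into a leaving group.

Step 15
Reactants: 21 (1S,2R,3E,7S,8R,12Z)-7,11-diacetoxy-8,11-epidioxycembra-3,12,15(17)-trien-16,2-olide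
Product: 23 (1S,2R,3E,7S,8R,11S,12Z)-7-acetoxy-8,11-epidioxycembra-3,12,15(17)-trien-16,2-olide (target), via peroxycarbenium triflate 22 (not isolated)
Conditions: Et3SiH (5 equiv), Me3SiOTf (0.3 equiv), CH2Cl2, −78 °C
Reagents that add atoms: none
Why: Ionic hydrogenation of a peroxycarbenium ion: Me3SiOTf ionises the ketal acetate (the peroxide oxygen stays) and Et3SiH delivers hydride to C11 on the face opposite the transannular bridge from C7, so C12 ends cis to C7 on the dioxane (11S).

## Compound list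

1 | (2E,6E)-farnesol | CC(C)=CCC/C(C)=C/CC/C(C)=C/CO | starting material
2 | (2E,6E)-10-bromo-3,7,11-trimethyldodeca-2,6-diene-1,11-diol (racemic) | CC(C)(O)C(Br)CC/C(C)=C/CC/C(C)=C/CO | intermediate
3 | (2E,6E)-10,11-epoxy-3,7,11-trimethyldodeca-2,6-dien-1-ol (racemic) | CC1(C)OC1CC/C(C)=C/CC/C(C)=C/CO | intermediate
4 | (4E,8E)-10-hydroxy-4,8-dimethyldeca-4,8-dienal | O=CCC/C(C)=C/CC/C(C)=C/CO | intermediate
5 | but-2-yn-1-ol | CC#CCO | starting material
6 | (Z)-3-iodobut-2-en-1-ol | C/C(I)=C/CO | intermediate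
7 | (Z)-1-bromo-3-iodobut-2-ene | C/C(I)=C/CBr | intermediate
8 | methyl propiolate | C#CC(=O)OC | starting material
9 | methyl (Z)-6-iodohept-5-en-2-ynoate | C/C(I)=C/CC#CC(=O)OC | intermediate
10 | 2-(iodomethyl)-4,4,5,5-tetramethyl-1,3,2-dioxaborolane | ICB1OC(C)(C)C(C)(C)O1 | starting material
11 | diisobutylaluminium allenolate of 9 | C/C(I)=C/CC=C=C(OC)O[Al](CC(C)C)CC(C)C | intermediate (not isolated)
12 | methyl (2Z,5Z)-6-iodo-2-[(4,4,5,5-tetramethyl-1,3,2-dioxaborolan-2-yl)methyl]hepta-2,5-dienoate | COC(=O)/C(CB1OC(C)(C)C(C)(C)O1)=C\C/C=C(/C)I | intermediate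
13 | methyl (2Z,5Z,10E,14E)-7,16-dihydroxy-6,10,14-trimethyl-2-[(Bpin)methyl]hexadeca-2,5,10,14-tetraenoate (racemic carbinol) | OC/C=C(\C)CC/C=C(\C)CCC(O)/C(C)=C\C/C=C(/CB1OC(C)(C)C(C)(C)O1)C(=O)OC | intermediate
14 | methyl (2Z,5Z,10E,14E)-7-hydroxy-6,10,14-trimethyl-16-oxo-2-[(Bpin)methyl]hexadeca-2,5,10,14-tetraenoate (racemic carbinol) | O=C/C=C(\C)CC/C=C(\C)CCC(O)/C(C)=C\C/C=C(/CB1OC(C)(C)C(C)(C)O1)C(=O)OC | intermediate
15 | macrocyclic (1S,2R) C2–O–Bpin borate with open methyl ester (C11 epimers) | CC1(C)OB(O[C@@H]2/C=C(\C)CC/C=C(\C)CCC(O)/C(C)=C\C[C@H]2C(=C)C(=O)OC)OC1(C)C | intermediate (not isolated)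
16 | (1S,2R,3E,7E,12Z)-11-hydroxycembra-3,7,12,15(17)-tetraen-16,2-olide (C11 epimers) | C=C1C(=O)O[C@@H]2/C=C(\C)CC/C=C(\C)CCC(O)/C(C)=C\C[C@@H]12 | intermediate
17 | (1S,2R,3E,7E,12Z)-11-oxocembra-3,7,12,15(17)-tetraen-16,2-olide | C=C1C(=O)O[C@@H]2/C=C(\C)CC/C=C(\C)CCC(=O)/C(C)=C\C[C@@H]12 | intermediate
18 | (1S,2R,3E,7S,8S,12Z)-7,8-epoxy-11-oxocembra-3,12,15(17)-trien-16,2-olide | C=C1C(=O)O[C@@H]2/C=C(\C)CC[C@@H]3O[C@@]3(C)CCC(=O)/C(C)=C\C[C@@H]12 | intermediate
19 | (1S,2R,3E,7S,8R,12Z)-8-hydroperoxy-7-hydroxy-11-oxocembra-3,12,15(17)-trien-16,2-olide | C=C1C(=O)O[C@@H]2/C=C(\C)CC[C@H](O)[C@](C)(OO)CCC(=O)/C(C)=C\C[C@@H]12 | intermediate (not isolated)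
20 | (1S,2R,3E,7S,8R,12Z)-7,11-dihydroxy-8,11-epidioxycembra-3,12,15(17)-trien-16,2-olide (C11 anomers) | C=C1C(=O)O[C@@H]2/C=C(\C)CC[C@H](O)[C@@]3(C)CCC(O)(OO3)/C(C)=C\C[C@@H]12 | intermediate
21 | (1S,2R,3E,7S,8R,12Z)-7,11-diacetoxy-8,11-epidioxycembra-3,12,15(17)-trien-16,2-olide (C11 anomers) | C=C1C(=O)O[C@@H]2/C=C(\C)CC[C@H](OC(C)=O)[C@@]3(C)CCC(OC(C)=O)(OO3)/C(C)=C\C[C@@H]12 | intermediate
22 | C11 peroxycarbenium triflate of 21 | C=C1C(=O)O[C@@H]2/C=C(\C)CC[C@H](OC(C)=O)[C@@]3(C)CCC(=[O+]O3)/C(C)=C\C[C@@H]12.[O-]S(=O)(=O)C(F)(F)F | intermediate (not isolated)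
23 | (1S,2R,3E,7S,8R,11S,12Z)-7-acetoxy-8,11-epidioxycembra-3,12,15(17)-trien-16,2-olide | C=C1C(=O)O[C@@H]2/C=C(\C)CC[C@H](OC(C)=O)[C@@]3(C)CC[C@H](OO3)/C(C)=C\C[C@@H]12 | target

## Step count and risk

Total steps: 15. Longest linear sequence: 12 (5 to 23, steps 4–15).

**Step 10 (the proposed new macrocyclisation).** The ester-deactivated boronate may be too slow under a phosphoric acid at pseudo-dilution, and the facial sense is only an analogy. The fallback uses known reactions only, sets out from 4 and 12, and returns at 18. It reverses the order of the two C–C couplings and moves enantiocontrol to the epoxidation.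
- Aldehyde 4 is protected (HC(OMe)3, MeOH, PPTS) as (2E,6E)-10,10-dimethoxy-3,7-dimethyldeca-2,6-dien-1-ol F1 and oxidised with MnO2 to (2E,6E)-10,10-dimethoxy-3,7-dimethyldeca-2,6-dienal F2.
- Heating F2 with 12 in toluene (100 °C, no catalyst; the uncatalysed, anti-selective closed-chair allylboration of 2-alkoxycarbonyl allylboronates is established) gives the racemic anti borate F3.
- PPTS lactonises F3 to the racemic trans lactone acetal F4, and PPTS in acetone/H2O frees the racemic lactone aldehyde F5.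
- Intramolecular Nozaki–Hiyama–Kishi coupling (CrCl2, cat. NiCl2, DMSO/THF, 2 mM) closes the 14-membered ring at C11–C12 and gives 16 together with its (1R,2S) mirror image F6.
- MnO2 gives 17 together with its (1R,2S) mirror image F7.
- Shi epoxidation with the ent-Shi ketone turns the two enantiomers into the diastereomers 18 and the (1R,2S,7S,8S)-epoxide F8, which are separated by chromatography (at most half of the material), and the route continues from 18.

**Step 13 (perhydrolysis in the presence of the C11 ketone).** The free C7 hydroxyl can compete for C11. The fallback sets out from 18 and returns at 23, and makes that reactivity the route.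
- After the H2O2/H3PMo12O40 treatment, crude 20 is stirred with CSA and 4 Å MS in CH2Cl2 so that C7–OH closes onto C11 and the material converges on the 2,3,5-trioxabicyclo[2.2.2]octane ketal F9.
- Et3SiH/TiCl4 (−78 °C) ionises the more Lewis-basic ether C11–O bond (as with mixed monoperoxyketals) and hydride enters anti to the departing C7 oxygen, giving the 7-hydroxy endoperoxide F10 (deacetyl 23).
- Ac2O/pyridine converts F10 into 23.

**Step 15 (silane reduction: C11 configuration, possible Hock-type fragmentation).** The fallback sets out from 18 and returns at 23. It sets C11–H before the peroxide ring is closed, so no peroxycarbenium ion is needed.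
- CBS reduction of 18 ((S)-2-methyl-CBS-oxazaborolidine, catecholborane, −78 °C) gives the (11R)-epoxy allylic alcohol F11.
- Mesylation (MsCl, Et3N, −40 °C) gives the allylic mesylate F12, which is displaced in the same flask by anhydrous H2O2 with inversion to the (11S)-hydroperoxide F13.
- Catalytic CSA triggers the known 6-exo opening of the 7,8-epoxide at C8 by the hydroperoxide and gives the same 7-hydroxy endoperoxide F10 as in the fallback for step 13; acetylation gives 23.

## Further compounds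

F1 | step 10 | (2E,6E)-10,10-dimethoxy-3,7-dimethyldeca-2,6-dien-1-ol | COC(OC)CC/C(C)=C/CC/C(C)=C/CO
F2 | step 10 | (2E,6E)-10,10-dimethoxy-3,7-dimethyldeca-2,6-dienal | COC(OC)CC/C(C)=C/CC/C(C)=C/C=O
F3 | step 10 | racemic anti O-Bpin borate from F2 and 12, open methyl ester (enantiomer leading to 16 drawn) | CC1(C)OB(O[C@H](/C=C(\C)CC/C=C(\C)CCC(OC)OC)[C@@H](C/C=C(/C)I)C(=C)C(=O)OC)OC1(C)C
F4 | step 10 | racemic trans α-methylene-γ-lactone dimethyl acetal with the (Z)-vinyl iodide side chain (enantiomer leading to 16 drawn) | C=C1C(=O)O[C@H](/C=C(\C)CC/C=C(\C)CCC(OC)OC)[C@H]1C/C=C(/C)I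
F5 | step 10 | racemic trans lactone aldehyde (enantiomer leading to 16 drawn) | C=C1C(=O)O[C@H](/C=C(\C)CC/C=C(\C)CCC=O)[C@H]1C/C=C(/C)I
F6 | step 10 | (1R,2S,3E,7E,12Z)-11-hydroxycembra-3,7,12,15(17)-tetraen-16,2-olide (mirror image of 16, C11 epimers) | C=C1C(=O)O[C@H]2/C=C(\C)CC/C=C(\C)CCC(O)/C(C)=C\C[C@H]12
F7 | step 10 | (1R,2S,3E,7E,12Z)-11-oxocembra-3,7,12,15(17)-tetraen-16,2-olide (mirror image of 17) | C=C1C(=O)O[C@H]2/C=C(\C)CC/C=C(\C)CCC(=O)/C(C)=C\C[C@H]12
F8 | step 10 | (1R,2S,3E,7S,8S,12Z)-7,8-epoxy-11-oxocembra-3,12,15(17)-trien-16,2-olide | C=C1C(=O)O[C@H]2/C=C(\C)CC[C@@H]3O[C@@]3(C)CCC(=O)/C(C)=C\C[C@H]12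
F9 | step 13 | (1S,2R,3E,7S,8R,12Z)-7,11-epoxy-8,11-epidioxycembra-3,12,15(17)-trien-16,2-olide (bicyclic trioxane ketal) | C=C1C(=O)O[C@@H]2/C=C(\C)CC[C@@H]3O[C@@]4(CC[C@@]3(C)OO4)/C(C)=C\C[C@@H]12
F10 | step 13 | (1S,2R,3E,7S,8R,11S,12Z)-7-hydroxy-8,11-epidioxycembra-3,12,15(17)-trien-16,2-olide | C=C1C(=O)O[C@@H]2/C=C(\C)CC[C@H](O)[C@@]3(C)CC[C@H](OO3)/C(C)=C\C[C@@H]12
F11 | step 15 | (1S,2R,3E,7S,8S,11R,12Z)-7,8-epoxy-11-hydroxycembra-3,12,15(17)-trien-16,2-olide | C=C1C(=O)O[C@@H]2/C=C(\C)CC[C@@H]3O[C@@]3(C)CC[C@@H](O)/C(C)=C\C[C@@H]12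
F12 | step 15 | (11R)-methanesulfonate of F11 | C=C1C(=O)O[C@@H]2/C=C(\C)CC[C@@H]3O[C@@]3(C)CC[C@@H](OS(C)(=O)=O)/C(C)=C\C[C@@H]12
F13 | step 15 | (1S,2R,3E,7S,8S,11S,12Z)-7,8-epoxy-11-hydroperoxycembra-3,12,15(17)-trien-16,2-olide | C=C1C(=O)O[C@@H]2/C=C(\C)CC[C@@H]3O[C@@]3(C)CC[C@H](OO)/C(C)=C\C[C@@H]12
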